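## The problem

The target 18 is a 2,2-disubstituted 2H-chromene. Its benzene ring (ring B) carries four contiguous substituents: the C8 phenol, the ring oxygen O1 at C8a, the pyran carbon C4 at C4a and, at C5, a 3-oxopropyl chain ending in a 2,4-dihydroxyphenyl ketone (ring A). C2 bears a methyl group and an (E)-4-hydroxy-4-methylpent-2-enyl chain. C2 is the only stereocentre; it is quaternary and (R), and nothing else in the molecule can relay chirality to it, so it must come from a catalyst or from the chiral pool. The C2–O1 bond is tertiary, allylic and an aryl ether at once: acid ionises it, and heat or light open the chromene electrocyclically to an achiral dienone, so after C2 is set the route is confined to near-neutral or basic steps at moderate temperature. The tertiary allylic alcohol eliminates or transposes under acid, the three alkenes exclude hydrogenation and hydrogenolysis, and three phenols must be freed at the end without acid, which points to silyl ethers and fluoride. The substitution pattern of ring B is better bought than made. The enabling feature is that C2 carries the ring alkene carbon C3 and the chain carbon C1': C1' and C2' can arrive as a vinyl group, so a precursor whose C2 holds two vinyl groups, the methyl group and the aryloxy oxygen is prochiral. Ring-closing metathesis of one of these vinyl groups with a vinyl group on C4a then forms C3=C4, closes the pyran ring and sets C2 in one event, and the second vinyl group remains as the handle for the side chain.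

## Retrosynthesis

**18 from 17.** Only O–Si bonds are cut. The three phenols are carried as silyl ethers (triisopropylsilyl at O8, tert-butyldimethylsilyl on ring A), so a buffered fluoride treatment ends the synthesis without acid, base or reduction. The tertiary alcohol is left free throughout.

**17 from 13 and 16.** The aryl–alkyl bond C5–CH2 is cut. The neighbouring cuts are poorer: the acyl–aryl bond would need Friedel–Crafts conditions, and the CH2–CH2 bond would need an enone reduction in the presence of three other alkenes. Cyclopropanol 16 is a ketone homoenolate in masked form, and palladium-catalysed ring-opening coupling with aryl bromide 13 delivers ring A with the ketone already at the correct oxidation level. The precursors are two fragments of comparable size. The forward step needs oxidative addition into a hindered, electron-rich aryl bromide and reductive elimination faster than β-hydride elimination.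

**16 from 15 and 14.** The two C–C bonds of the cyclopropane are cut (ester cyclopropanation with a titanacyclopropane) and then the two O–Si bonds, leading to the commercial ester 14.

**13 from 11, 9 and 7.** The side chain is cut at the two C4'–CH3 bonds (double methyl addition to enoate 11), at C2'=C3' (two-carbon Wittig extension of aldehyde 10, which fixes the E geometry) and at C2'–O (anti-Markovnikov hydration of the vinyl group of 7 to alcohol 9). Aldehyde 10 has the aryloxy group of C2 in the β position and could open the ring by β-elimination, so it is made and consumed in one flask. The ketone of the C5 chain would not survive the methyl addition, so the bromide is carried as far as 13.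

**7 from 6.** The C3=C4 bond is cut. Triene 6 is achiral and open-chain at the pyran, and the forward reaction must select one of two enantiotopic vinyl groups. Cutting O1–C2 or C4–C4a instead is possible (see the roads not taken) but would leave either the ring alkene or the catalyst control less secure.

**6 from 5, 3 and 4.** The styrene C=C bond is cut (methylenation of aldehyde 5), then the C8a–O1 bond (displacement of fluoride from 3 by the alkoxide of dienol 4). The formyl group does double duty: it activates the fluoride and then becomes the styrene. Forming the O–C(tertiary) bond from a phenol instead would need a tertiary electrophile and is kept in reserve.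

**3 from 2 and 1.** The O8 methyl ether of commercial 1 cannot be cleaved once the tertiary allylic ether is present, so it is exchanged for triisopropylsilyl at the outset.

## Roads not taken

Alternative 1: Ring A is cut across two C–C bonds by a retro-Diels–Alder step. In the forward sense the chromene-tethered ethynyl ketone A2 and 1-methoxy-1,3-bis(trimethylsilyloxy)buta-1,3-diene A3 combine, methanol is lost, and the doubly protected target A1 emerges with both ring A phenols in place. Its merits are that the polarity of A3 fixes the 2,4-dihydroxy pattern, that ring A needs no protecting groups, and that no ortho-silyloxy cyclopropanol is required. Its weak points are that it builds a ring that can be bought, that A2 needs several steps from the C5 bromide and is a strong Michael acceptor, that the cycloaddition needs heating the 2H-chromene tolerates poorly, and that C2 and the pyran ring are not addressed at all. In the ring A endgame it is milder than a late palladium coupling of a hindered bromide. Against that, the chosen plan obtains ring A in two steps from ester 14 and uses its key step on the only stereochemical problem.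

Alternative 2: O1–C2 and C1'–C2' are cut. The alkenylphenol A5 undergoes enantioselective oxypalladation with Pd(OCOCF3)2, a chiral bis(oxazoline) and a quinone reoxidant; the resulting alkylpalladium has no β-hydrogen and is trapped by methyl acrylate A6 to give chroman A4. Two bonds, the ring and C2 form at once, and the E-enoate arrives directly. In this respect it is better than the chosen plan, which needs hydroboration, oxidation and olefination after the key step and passes through a β-aryloxy aldehyde. Its weak points are that A4 is a chroman, so C3=C4 must be introduced later by benzylic dehydrogenation of an arene deactivated by the peri bromine with a sensitive side chain present, and that the aryl bromide must survive zerovalent palladium formed in every turnover. A5 also needs its own synthesis. The chosen plan sets against the better bond economy that the ring alkene is formed in the stereodetermining step at the correct oxidation level.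

Alternative 3: C4–C4a is cut. The bis-alkynyl ether A8 cyclises under a chiral cationic complex of monovalent gold (a bisphosphine(AuCl)2 complex activated by AgSbF6) by 6-endo-dig hydroarylation at the only free ortho carbon, and selection of one ethynyl group gives A7. It shares the desymmetrisation logic, avoids both the displacement at a crowded carbon and the methylenation, and the ethynyl group of A7 gives the acetaldehyde in one hydroboration–oxidation, so it is as short as the chosen plan or one step shorter. Its weak points are that the attacking carbon is deactivated by the adjacent bromine, that 5-exo closure competes, that the linear gold centre holds the ligand far from a prochiral carbon differentiated only by methyl against aryloxy, that terminal alkynes sequester gold as acetylides, and that a thermal propargyl Claisen route to racemic A7 exists as background. The chosen plan sets against the shorter sequence a catalyst family with documented enantiotopic alkene selection in forming cyclic tertiary ethers and the absence of any uncatalysed cyclisation.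

Key step: step 5

Assumption: which antipode of the biphenolate ligand leads to (R)-7 cannot be derived reliably on paper for this substrate; one trial with each antipode settles it, and the route is written for the antipode that gives (R)-7.

## Route

Step 1
Reactants: 1 6-bromo-2-fluoro-3-methoxybenzaldehyde
Product: 2 6-bromo-2-fluoro-3-hydroxybenzaldehyde
Conditions: BBr3, CH2Cl2, −78 °C to 0 °C; H2O
Reagents that add atoms: none
Why: Lewis-acid cleavage of an aryl methyl ether; the aryl fluoride, aryl bromide and formyl group are inert at low temperature and the aldehyde is returned on hydrolysis.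

Step 2
Reactants: 2 6-bromo-2-fluoro-3-hydroxybenzaldehyde
Product: 3 6-bromo-2-fluoro-3-(triisopropylsilyloxy)benzaldehyde
Conditions: TIPSCl, imidazole, DMF, rt
Reagents that add atoms: triisopropylsilyl chloride, CC(C)[Si](Cl)(C(C)C)C(C)C
Why: Silylation of a phenol; the hindered triisopropylsilyl ether is chosen because it should withstand alkoxide, ylide, Grignard and palladium conditions and falls to fluoride at the end.

Step 3
Reactants: 3 6-bromo-2-fluoro-3-(triisopropylsilyloxy)benzaldehyde; 4 3-methylpenta-1,4-dien-3-ol
Product: 5 6-bromo-2-[(3-methylpenta-1,4-dien-3-yl)oxy]-3-(triisopropylsilyloxy)benzaldehyde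
Conditions: 4, KH, THF, 0 °C; then 3, 18-crown-6 (cat.), −20 °C to rt
Reagents that add atoms: none
Why: Nucleophilic aromatic substitution by addition–elimination: the ortho formyl group stabilises the Meisenheimer adduct, and fluoride leaves far faster than the equally ortho-placed bromide. Tertiary potassium alkoxides are known to displace fluoride from o-fluorobenzaldehydes, and preforming the alkoxide keeps the hydride base away from the aldehyde.

Step 4
Reactants: 5 6-bromo-2-[(3-methylpenta-1,4-dien-3-yl)oxy]-3-(triisopropylsilyloxy)benzaldehyde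
Product: 6 4-bromo-2-[(3-methylpenta-1,4-dien-3-yl)oxy]-1-(triisopropylsilyloxy)-3-vinylbenzene
Conditions: MePPh3Br, KOtBu, THF, 0 °C; then 5, 0 °C to rt
Reagents that add atoms: methyltriphenylphosphonium bromide, C[P+](c1ccccc1)(c1ccccc1)c1ccccc1.[Br-]
Why: Wittig methylenation of a non-enolisable aldehyde; the unstabilised ylide adds even to di-ortho-substituted benzaldehydes and leaves the aryl bromide, silyl ether and tertiary ether untouched at room temperature.

Step 5
Reactants: 6 4-bromo-2-[(3-methylpenta-1,4-dien-3-yl)oxy]-1-(triisopropylsilyloxy)-3-vinylbenzene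
Product: 7 (2R)-5-bromo-2-methyl-8-(triisopropylsilyloxy)-2-vinyl-2H-chromene
Conditions: Mo(N-2,6-iPr2C6H3)(CHCMe2Ph)[3,3'-tBu2-5,5',6,6'-Me4-biphenyl-2,2'-diolate] (one antipode, 5–10 mol%), benzene, 22 to 50 °C, argon sweep, dark
Reagents that add atoms: none
Why: Olefin metathesis by [2+2] cycloaddition and cycloreversion at a hexavalent molybdenum alkylidene: the neophylidene exchanges onto the styrene terminus, the arylidene adds to one of the two enantiotopic vinyl groups, and cycloreversion of the molybdacyclobutane releases the C3=C4 bond with loss of ethene. The closest known reaction types are the desymmetrising ring-closing metathesis of prochiral trienes to unsaturated cyclic tertiary ethers with molybdenum biphenolates and the molybdenum-catalysed enantioselective metathesis of styrenyl ethers to 2-substituted 2H-chromenes. The pyran ring closes as a six-membered ring between the aryl-bound vinyl group and one carbinol vinyl group; the two carbinol vinyl groups cannot close on each other, so the second one is left as the C1'–C2' handle. C2 is set by catalyst control alone: the biphenolate and the arylimido group make the two vinyl groups diastereotopic in the metallacyclobutane, where methyl and aryloxy occupy different quadrants. The step needs only enantiotopic-group selection, helped by the quaternary carbon that holds both vinyl groups near the tethered alkylidene and by the absence of any uncatalysed cyclisation. Ethene is swept out to suppress ring opening of 7 by the methylidene, the one pathway that could erode enantiomeric purity. The aryl bromide, the silyl ether and the hindered remaining vinyl group should be spectators.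

Step 6
Reactants: 7 (2R)-5-bromo-2-methyl-8-(triisopropylsilyloxy)-2-vinyl-2H-chromene
Product: 9 2-[(2R)-5-bromo-2-methyl-8-(triisopropylsilyloxy)-2H-chromen-2-yl]ethan-1-ol, via B-alkyl-9-borabicyclo[3.3.1]nonane adduct 8 (not isolated)
Conditions: 9-BBN, THF, 0 °C to rt; then NaBO3·4H2O, H2O, rt
Reagents that add atoms: 9-borabicyclo[3.3.1]nonane (boron carried only in 8), C1CC2CCCC(C1)B2; sodium perborate (supplies the hydroxyl oxygen), [Na+].[Na+].O[B-]1(O)OO[B-](O)(O)OO1
Why: Hydroboration–oxidation; 9-BBN adds to the monosubstituted vinyl group much faster than to the cis-disubstituted conjugated ring alkene and places boron on the terminal carbon, and the mild perborate oxidation spares the aryl silyl ether. C2 is not involved.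

Step 7
Reactants: 9 2-[(2R)-5-bromo-2-methyl-8-(triisopropylsilyloxy)-2H-chromen-2-yl]ethan-1-ol
Product: 11 methyl (2E)-4-[(2R)-5-bromo-2-methyl-8-(triisopropylsilyloxy)-2H-chromen-2-yl]but-2-enoate, via aldehyde 10 (not isolated)
Conditions: Dess–Martin periodinane, NaHCO3, CH2Cl2, 0 °C to rt; then Ph3P=CHCO2Me, rt
Reagents that add atoms: methyl (triphenylphosphoranylidene)acetate, COC(=O)C=P(c1ccccc1)(c1ccccc1)c1ccccc1
Why: One-flask Dess–Martin oxidation and Wittig olefination; the β-aryloxy aldehyde 10 meets only a neutral stabilised ylide and is never isolated or exposed to base, and the stabilised ylide should give the E-enoate.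

Step 8
Reactants: 11 methyl (2E)-4-[(2R)-5-bromo-2-methyl-8-(triisopropylsilyloxy)-2H-chromen-2-yl]but-2-enoate
Product: 13 (3E)-5-[(2R)-5-bromo-2-methyl-8-(triisopropylsilyloxy)-2H-chromen-2-yl]-2-methylpent-3-en-2-ol, via enone 12 (not isolated)
Conditions: MeMgBr (3.5 equiv), THF, −78 °C to 0 °C; aq NH4Cl
Reagents that add atoms: methylmagnesium bromide, C[Mg]Br
Why: Double Grignard addition to an ester through the methyl ketone 12; the hard methyl nucleophile adds 1,2 to the enoate and the enone faster than it deprotonates the γ-position, and the aryl bromide and silyl ether are inert at this temperature.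

Step 9
Reactants: 14 methyl 2,4-dihydroxybenzoate
Product: 15 methyl 2,4-bis(tert-butyldimethylsilyloxy)benzoate
Conditions: TBSCl (2.5 equiv), imidazole, DMF, rt to 40 °C
Reagents that add atoms: tert-butyldimethylsilyl chloride, CC(C)(C)[Si](C)(C)Cl
Why: Silylation of both phenols; excess reagent and gentle warming bring in the hydrogen-bonded 2-hydroxyl group.

Step 10
Reactants: 15 methyl 2,4-bis(tert-butyldimethylsilyloxy)benzoate
Product: 16 1-[2,4-bis(tert-butyldimethylsilyloxy)phenyl]cyclopropan-1-ol
Conditions: EtMgBr (3 equiv), Ti(OiPr)4 (0.3 equiv), THF, 0 °C to rt; aq NH4Cl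
Reagents that add atoms: ethylmagnesium bromide, CC[Mg]Br
Why: Kulinkovich cyclopropanation; the titanacyclopropane formed from EtMgBr and Ti(OiPr)4 acts as a 1,2-dicarbanion toward the aryl ester, and aryl silyl ethers tolerate the magnesium and titanium alkoxides at this temperature.

Step 11
Reactants: 13 (3E)-5-[(2R)-5-bromo-2-methyl-8-(triisopropylsilyloxy)-2H-chromen-2-yl]-2-methylpent-3-en-2-ol; 16 1-[2,4-bis(tert-butyldimethylsilyloxy)phenyl]cyclopropan-1-ol
Product: 17 1-[2,4-bis(tert-butyldimethylsilyloxy)phenyl]-3-[(2R)-2-[(2E)-4-hydroxy-4-methylpent-2-en-1-yl]-2-methyl-8-(triisopropylsilyloxy)-2H-chromen-5-yl]propan-1-one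
Conditions: Pd(OAc)2 (5 mol%), XPhos (10 mol%), Cs2CO3, toluene, 80 °C, dark
Reagents that add atoms: none
Why: Palladium-catalysed ring-opening cross-coupling of a cyclopropanol with an aryl bromide: zerovalent palladium inserts into C5–Br, the cyclopropanolate displaces bromide, β-carbon elimination gives the palladium homoenolate and reductive elimination forms the C5–CH2 bond. The bulky biaryl phosphine should favour reductive elimination over β-hydride elimination, and the hindered tertiary alcohol of 13 is a spectator.

Step 12
Reactants: 17 1-[2,4-bis(tert-butyldimethylsilyloxy)phenyl]-3-[(2R)-2-[(2E)-4-hydroxy-4-methylpent-2-en-1-yl]-2-methyl-8-(triisopropylsilyloxy)-2H-chromen-5-yl]propan-1-one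
Product: 18 1-(2,4-dihydroxyphenyl)-3-[(2R)-8-hydroxy-2-[(2E)-4-hydroxy-4-methylpent-2-en-1-yl]-2-methyl-2H-chromen-5-yl]propan-1-one
Conditions: Bu4NF (3.5 equiv), AcOH (3.5 equiv), THF, 0 °C, dark
Reagents that add atoms: none
Why: Fluoride cleavage of three aryl silyl ethers; the acetic acid buffer keeps the liberated phenols protonated, and neither the chromene, the tertiary allylic alcohol nor C2 is touched.

## Compound list

1 | 6-bromo-2-fluoro-3-methoxybenzaldehyde | COc1ccc(Br)c(C=O)c1F | starting material
2 | 6-bromo-2-fluoro-3-hydroxybenzaldehyde | Oc1ccc(Br)c(C=O)c1F | intermediate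
3 | 6-bromo-2-fluoro-3-(triisopropylsilyloxy)benzaldehyde | CC(C)[Si](Oc1ccc(Br)c(C=O)c1F)(C(C)C)C(C)C | intermediate
4 | 3-methylpenta-1,4-dien-3-ol | C=CC(C)(O)C=C | starting material
5 | 6-bromo-2-[(3-methylpenta-1,4-dien-3-yl)oxy]-3-(triisopropylsilyloxy)benzaldehyde | C=CC(C)(C=C)Oc1c(O[Si](C(C)C)(C(C)C)C(C)C)ccc(Br)c1C=O | intermediate
6 | 4-bromo-2-[(3-methylpenta-1,4-dien-3-yl)oxy]-1-(triisopropylsilyloxy)-3-vinylbenzene | C=CC(C)(C=C)Oc1c(O[Si](C(C)C)(C(C)C)C(C)C)ccc(Br)c1C=C | intermediate
7 | (2R)-5-bromo-2-methyl-8-(triisopropylsilyloxy)-2-vinyl-2H-chromene | C=C[C@]1(C)C=Cc2c(Br)ccc(O[Si](C(C)C)(C(C)C)C(C)C)c2O1 | intermediate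
8 | 9-{2-[(2R)-5-bromo-2-methyl-8-(triisopropylsilyloxy)-2H-chromen-2-yl]ethyl}-9-borabicyclo[3.3.1]nonane | C1CC2CCCC(C1)B2CC[C@]1(C)C=Cc2c(Br)ccc(O[Si](C(C)C)(C(C)C)C(C)C)c2O1 | intermediate (not isolated)
9 | 2-[(2R)-5-bromo-2-methyl-8-(triisopropylsilyloxy)-2H-chromen-2-yl]ethan-1-ol | OCC[C@]1(C)C=Cc2c(Br)ccc(O[Si](C(C)C)(C(C)C)C(C)C)c2O1 | intermediate
10 | 2-[(2R)-5-bromo-2-methyl-8-(triisopropylsilyloxy)-2H-chromen-2-yl]acetaldehyde | O=CC[C@]1(C)C=Cc2c(Br)ccc(O[Si](C(C)C)(C(C)C)C(C)C)c2O1 | intermediate (not isolated)
11 | methyl (2E)-4-[(2R)-5-bromo-2-methyl-8-(triisopropylsilyloxy)-2H-chromen-2-yl]but-2-enoate | COC(=O)/C=C/C[C@]1(C)C=Cc2c(Br)ccc(O[Si](C(C)C)(C(C)C)C(C)C)c2O1 | intermediate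
12 | (3E)-5-[(2R)-5-bromo-2-methyl-8-(triisopropylsilyloxy)-2H-chromen-2-yl]pent-3-en-2-one | CC(=O)/C=C/C[C@]1(C)C=Cc2c(Br)ccc(O[Si](C(C)C)(C(C)C)C(C)C)c2O1 | intermediate (not isolated)
13 | (3E)-5-[(2R)-5-bromo-2-methyl-8-(triisopropylsilyloxy)-2H-chromen-2-yl]-2-methylpent-3-en-2-ol | CC(C)(O)/C=C/C[C@]1(C)C=Cc2c(Br)ccc(O[Si](C(C)C)(C(C)C)C(C)C)c2O1 | intermediate
14 | methyl 2,4-dihydroxybenzoate | COC(=O)c1ccc(O)cc1O | starting material
15 | methyl 2,4-bis(tert-butyldimethylsilyloxy)benzoate | COC(=O)c1ccc(O[Si](C)(C)C(C)(C)C)cc1O[Si](C)(C)C(C)(C)C | intermediate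
16 | 1-[2,4-bis(tert-butyldimethylsilyloxy)phenyl]cyclopropan-1-ol | OC1(CC1)c1ccc(O[Si](C)(C)C(C)(C)C)cc1O[Si](C)(C)C(C)(C)C | intermediate
17 | 1-[2,4-bis(tert-butyldimethylsilyloxy)phenyl]-3-[(2R)-2-[(2E)-4-hydroxy-4-methylpent-2-en-1-yl]-2-methyl-8-(triisopropylsilyloxy)-2H-chromen-5-yl]propan-1-one | CC(C)(O)/C=C/C[C@]1(C)C=Cc2c(CCC(=O)c3ccc(O[Si](C)(C)C(C)(C)C)cc3O[Si](C)(C)C(C)(C)C)ccc(O[Si](C(C)C)(C(C)C)C(C)C)c2O1 | intermediate
18 | 1-(2,4-dihydroxyphenyl)-3-[(2R)-8-hydroxy-2-[(2E)-4-hydroxy-4-methylpent-2-en-1-yl]-2-methyl-2H-chromen-5-yl]propan-1-one | CC(C)(O)/C=C/C[C@]1(C)C=Cc2c(CCC(=O)c3ccc(O)cc3O)ccc(O)c2O1 | target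

## Step count and risks

Total: 12 steps. Longest linear sequence: 10 steps (steps 1 to 8, 11 and 12); steps 9 and 10 form the side branch.

**Step 5 (key step).** The catalyst may discriminate poorly between the two enantiotopic vinyl groups, since methyl and aryloxy differ only moderately in the metallacycle. Turnover at the doubly ortho-substituted styrene may be slow, and reversible ring opening of the product by the methylidene may erode the enantiomeric purity. The fallback takes C2 from the chiral pool and sets out from 3.
- The potassium alkoxide of purchased (R)-linalool (C=C[C@](C)(O)CCC=C(C)C, from KH) displaces the fluoride as in step 3 to give 6-bromo-2-{[(3R)-3,7-dimethylocta-1,6-dien-3-yl]oxy}-3-(triisopropylsilyloxy)benzaldehyde F1.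
- Wittig methylenation as in step 4 gives 4-bromo-2-{[(3R)-3,7-dimethylocta-1,6-dien-3-yl]oxy}-1-(triisopropylsilyloxy)-3-vinylbenzene F2.
- Ring-closing metathesis with the achiral RuCl2(H2IMes)(PCy3)(=CHPh) in CH2Cl2 joins the styrene and the vinyl group, the trisubstituted alkene being a spectator, and gives (2R)-5-bromo-2-methyl-2-(4-methylpent-3-en-1-yl)-8-(triisopropylsilyloxy)-2H-chromene F3.
- A Schenck ene reaction (O2, visible light, tetraphenylporphyrin, CH2Cl2, 0 °C) transposes the trisubstituted alkene to (2R)-5-bromo-2-[(2E)-4-hydroperoxy-4-methylpent-2-en-1-yl]-2-methyl-8-(triisopropylsilyloxy)-2H-chromene F4, which is separated from its secondary regioisomer after reduction with PPh3.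
- The reduction gives 13, where the route is rejoined.

**Step 3.** Substitution at a carbon flanked by the formyl and the bulky silyloxy group may be slow, and the alkoxide may instead transfer the silyl group from the aryl oxygen or add to the aldehyde. The fallback forms the O–C(tertiary) bond from a phenol and sets out from 3.
- The small alkoxide of 2-(methylsulfonyl)ethanol (NaH, DMF, 0 °C) displaces fluoride to give 6-bromo-2-[2-(methylsulfonyl)ethoxy]-3-(triisopropylsilyloxy)benzaldehyde F5, which is not isolated and eliminates in the same flask to 6-bromo-2-hydroxy-3-(triisopropylsilyloxy)benzaldehyde F6.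
- Purchased 3-methylpent-1-en-4-yn-3-ol is converted (n-BuLi, ClCO2Me) into methyl 3-methylpent-1-en-4-yn-3-yl carbonate F7.
- Copper-catalysed propargylic etherification of F6 with F7 (CuCl2 cat., DBU, MeCN, 0 °C) gives racemic 6-bromo-2-[(3-methylpent-1-en-4-yn-3-yl)oxy]-3-(triisopropylsilyloxy)benzaldehyde F8.
- Semihydrogenation of the ethynyl group (H2, Pd/CaCO3 poisoned with Pb(OAc)2, quinoline) erases the stereocentre and gives 5, where the route is rejoined.

**Step 11.** β-Hydride elimination of the palladium homoenolate may give the aryl vinyl ketone and the debrominated chromene, oxidative addition into the hindered electron-rich bromide may be slow, and the ortho silyl group may migrate to the cyclopropanol oxygen under base. The fallback is a Heck arylation with chain walking and sets out from 13.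
- Purchased 2,4-dihydroxybenzaldehyde is silylated as in step 9 to 2,4-bis(tert-butyldimethylsilyloxy)benzaldehyde F9.
- Addition of CH2=CHMgBr (THF, −78 °C) gives racemic 1-[2,4-bis(tert-butyldimethylsilyloxy)phenyl]prop-2-en-1-ol F10.
- Heck reaction of 13 with F10 (Pd(OAc)2, Bu4NCl, NaHCO3, DMF, 90 °C) places the aryl group on the terminal carbon; β-hydride elimination toward the carbinol and tautomerisation give ketone 17, where the route is rejoined.

**Step 7.** β-Elimination of the C2 aryloxide from enolisable aldehyde 10 (retro-oxa-Michael ring opening) may destroy the configuration of C2. The fallback reverses the polarity of the olefination so that no carbonyl group sits β to O1, and sets out from 9.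
- Mitsunobu reaction with 1-phenyl-1H-tetrazole-5-thiol (PPh3, DIAD, THF) gives 5-({2-[(2R)-5-bromo-2-methyl-8-(triisopropylsilyloxy)-2H-chromen-2-yl]ethyl}sulfanyl)-1-phenyl-1H-tetrazole F11.
- Oxidation with H2O2 and (NH4)6Mo7O24 in EtOH gives 5-({2-[(2R)-5-bromo-2-methyl-8-(triisopropylsilyloxy)-2H-chromen-2-yl]ethyl}sulfonyl)-1-phenyl-1H-tetrazole F12.
- The partner is made from purchased methyl 2-hydroxy-2-methylpropanoate by silylation to methyl 2-methyl-2-(triethylsilyloxy)propanoate F13 and reduction with i-Bu2AlH at −78 °C to 2-methyl-2-(triethylsilyloxy)propanal F14.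
- Julia–Kocienski olefination of F12 with F14 (KN(SiMe3)2, DME, −60 °C) gives (2R)-5-bromo-2-methyl-2-[(2E)-4-methyl-4-(triethylsilyloxy)pent-2-en-1-yl]-8-(triisopropylsilyloxy)-2H-chromene F15. The sulfonyl carbanion is two carbons from C2 and cannot expel the aryloxide.
- Mild hydrolysis of the triethylsilyl ether (AcOH, THF, H2O, rt) gives 13, where the route is rejoined.

## Further compounds

F1 | step 5 | 6-bromo-2-{[(3R)-3,7-dimethylocta-1,6-dien-3-yl]oxy}-3-(triisopropylsilyloxy)benzaldehyde | C=C[C@](C)(Oc1c(O[Si](C(C)C)(C(C)C)C(C)C)ccc(Br)c1C=O)CCC=C(C)C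
F2 | step 5 | 4-bromo-2-{[(3R)-3,7-dimethylocta-1,6-dien-3-yl]oxy}-1-(triisopropylsilyloxy)-3-vinylbenzene | C=C[C@](C)(Oc1c(O[Si](C(C)C)(C(C)C)C(C)C)ccc(Br)c1C=C)CCC=C(C)C
F3 | step 5 | (2R)-5-bromo-2-methyl-2-(4-methylpent-3-en-1-yl)-8-(triisopropylsilyloxy)-2H-chromene | CC(C)=CCC[C@]1(C)C=Cc2c(Br)ccc(O[Si](C(C)C)(C(C)C)C(C)C)c2O1
F4 | step 5 | (2R)-5-bromo-2-[(2E)-4-hydroperoxy-4-methylpent-2-en-1-yl]-2-methyl-8-(triisopropylsilyloxy)-2H-chromene | CC(C)(OO)/C=C/C[C@]1(C)C=Cc2c(Br)ccc(O[Si](C(C)C)(C(C)C)C(C)C)c2O1
F5 | step 3 | 6-bromo-2-[2-(methylsulfonyl)ethoxy]-3-(triisopropylsilyloxy)benzaldehyde | CS(=O)(=O)CCOc1c(O[Si](C(C)C)(C(C)C)C(C)C)ccc(Br)c1C=O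
F6 | step 3 | 6-bromo-2-hydroxy-3-(triisopropylsilyloxy)benzaldehyde | O=Cc1c(Br)ccc(O[Si](C(C)C)(C(C)C)C(C)C)c1O
F7 | step 3 | methyl 3-methylpent-1-en-4-yn-3-yl carbonate (racemic) | COC(=O)OC(C)(C=C)C#C
F8 | step 3 | 6-bromo-2-[(3-methylpent-1-en-4-yn-3-yl)oxy]-3-(triisopropylsilyloxy)benzaldehyde (racemic) | C#CC(C)(C=C)Oc1c(O[Si](C(C)C)(C(C)C)C(C)C)ccc(Br)c1C=O
F9 | step 11 | 2,4-bis(tert-butyldimethylsilyloxy)benzaldehyde | O=Cc1ccc(O[Si](C)(C)C(C)(C)C)cc1O[Si](C)(C)C(C)(C)C
F10 | step 11 | 1-[2,4-bis(tert-butyldimethylsilyloxy)phenyl]prop-2-en-1-ol (racemic) | C=CC(O)c1ccc(O[Si](C)(C)C(C)(C)C)cc1O[Si](C)(C)C(C)(C)C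
F11 | step 7 | 5-({2-[(2R)-5-bromo-2-methyl-8-(triisopropylsilyloxy)-2H-chromen-2-yl]ethyl}sulfanyl)-1-phenyl-1H-tetrazole | c1ccc(cc1)-n1nnnc1SCC[C@]1(C)C=Cc2c(Br)ccc(O[Si](C(C)C)(C(C)C)C(C)C)c2O1
F12 | step 7 | 5-({2-[(2R)-5-bromo-2-methyl-8-(triisopropylsilyloxy)-2H-chromen-2-yl]ethyl}sulfonyl)-1-phenyl-1H-tetrazole | c1ccc(cc1)-n1nnnc1S(=O)(=O)CC[C@]1(C)C=Cc2c(Br)ccc(O[Si](C(C)C)(C(C)C)C(C)C)c2O1
F13 | step 7 | methyl 2-methyl-2-(triethylsilyloxy)propanoate | CC[Si](CC)(CC)OC(C)(C)C(=O)OC
F14 | step 7 | 2-methyl-2-(triethylsilyloxy)propanal | CC[Si](CC)(CC)OC(C)(C)C=O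
F15 | step 7 | (2R)-5-bromo-2-methyl-2-[(2E)-4-methyl-4-(triethylsilyloxy)pent-2-en-1-yl]-8-(triisopropylsilyloxy)-2H-chromene | CC[Si](CC)(CC)OC(C)(C)/C=C/C[C@]1(C)C=Cc2c(Br)ccc(O[Si](C(C)C)(C(C)C)C(C)C)c2O1
A1 | alternative 1 | 1-(2,4-dihydroxyphenyl)-3-[(2R)-2-methyl-2-[(2E)-4-methyl-4-(triethylsilyloxy)pent-2-en-1-yl]-8-(triisopropylsilyloxy)-2H-chromen-5-yl]propan-1-one | CC(C)(O[Si](CC)(CC)CC)/C=C/C[C@]1(C)C=Cc2c(CCC(=O)c3ccc(O)cc3O)ccc(O[Si](C(C)C)(C(C)C)C(C)C)c2O1
A2 | alternative 1 | 5-[(2R)-2-methyl-2-[(2E)-4-methyl-4-(triethylsilyloxy)pent-2-en-1-yl]-8-(triisopropylsilyloxy)-2H-chromen-5-yl]pent-1-yn-3-one | CC(C)(O[Si](CC)(CC)CC)/C=C/C[C@]1(C)C=Cc2c(CCC(=O)C#C)ccc(O[Si](C(C)C)(C(C)C)C(C)C)c2O1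
A3 | alternative 1 | 1-methoxy-1,3-bis(trimethylsilyloxy)buta-1,3-diene | COC(O[Si](C)(C)C)=CC(=C)O[Si](C)(C)C
A4 | alternative 2 | methyl (2E)-4-[(2S)-5-bromo-2-methyl-8-(triisopropylsilyloxy)chroman-2-yl]but-2-enoate (same spatial arrangement at C2 as the target) | COC(=O)/C=C/C[C@]1(C)CCc2c(Br)ccc(O[Si](C(C)C)(C(C)C)C(C)C)c2O1
A5 | alternative 2 | 3-bromo-2-(3-methylbut-3-en-1-yl)-6-(triisopropylsilyloxy)phenol | C=C(C)CCc1c(Br)ccc(O[Si](C(C)C)(C(C)C)C(C)C)c1O
A6 | alternative 2 | methyl acrylate | C=CC(=O)OC
A7 | alternative 3 | (2S)-5-bromo-2-ethynyl-2-methyl-8-(triisopropylsilyloxy)-2H-chromene (same spatial arrangement at C2 as the target) | C#C[C@]1(C)C=Cc2c(Br)ccc(O[Si](C(C)C)(C(C)C)C(C)C)c2O1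
A8 | alternative 3 | 4-bromo-2-[(3-methylpenta-1,4-diyn-3-yl)oxy]-1-(triisopropylsilyloxy)benzene | C#CC(C)(C#C)Oc1cc(Br)ccc1O[Si](C(C)C)(C(C)C)C(C)C
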